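**Retrosynthetic overview**

1. Numbering used: ring A = C1–C5 and C10 (gem-dimethyl on C4); ring B = C5–C10 (methyl on C8, exocyclic C9=C11); ring C = the arene. The C11–aryl bond comes from an aryllithium and a C11 aldehyde, E1 dehydration then gives the E C9=C11 alkene; C11 comes from a C9 ketone by one-carbon homologation.
2. Ring A is opened at C3–C4: a tertiary C4 radical, made by metal-hydride hydrogen-atom transfer to an isopropenyl group on C5, adds 6-endo to a C2=C3 vinyl sulfone carried by C10. The sulfonyl group is only an activating group and is stripped, together with the enone, by Li/NH3.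
3. Enabling feature: the gem-dimethyl quaternary carbon C4 of ring A is bonded directly to the ring-fusion methine C5, and ring B carries the C8 methyl beside C9. This is the isopropenyl/2-methylcyclohexenone pattern of (S)-carvone, whose isopropenyl CH2 becomes the second C4 methyl when the radical is formed.
4. Stereocontrol: C5 from carvone; quaternary C10 by two enolate alkylations (arm first, methyl second and anti to isopropenyl, so the arms on C5 and C10 are cis and the decalin is cis-fused); C8 by equilibration of the C9 ketone.
5. Ring order: ring B (carvone) and ring C (2,4,5-trihydroxybenzaldehyde) are bought; ring A is the only ring built and is closed in step 4.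

Key step: step 4

Remark on the chemistry: the SMILES is read as a cis-fused decalin (H on C5, methyl on C10 and methyl on C8 on one face; 5R,8S,10S in the numbering above) with an E alkene, and the route is designed for exactly this configuration.

**Route**

Step 1
Reactants: 1 (S)-(+)-carvone; 2 2,3-dibromoprop-1-ene
Product: 4 (5S,6R)-6-(2-bromoprop-2-en-1-yl)-2-methyl-5-(prop-1-en-2-yl)cyclohex-2-en-1-one, via lithium enolate 3 (not isolated)
Conditions: LiN(i-Pr)2 (LDA, 1.05 equiv), THF, −78 °C; then 2, −78 → 0 °C
Reagents that add atoms: none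
Why: Kinetic α′-deprotonation of the enone and SN2 allylation of the cross-conjugated lithium enolate (a standard carvone alkylation) should install the three-carbon arm that becomes C1–C3; the electrophile enters anti to the isopropenyl group, but this centre is re-enolised in step 2, so its configuration is immaterial.

Step 2
Reactants: 4
Product: 6 (5R,6S)-6-(2-bromoprop-2-en-1-yl)-2,6-dimethyl-5-(prop-1-en-2-yl)cyclohex-2-en-1-one, via lithium enolate 5 (not isolated)
Conditions: LiN(i-Pr)2, THF, −78 °C; MeI, −78 → −20 °C
Reagents that add atoms: iodomethane, CI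
Why: Enolate C-methylation under substrate-controlled 1,2-induction: methyl iodide should attack the tetrasubstituted enolate on the face opposite the adjacent isopropenyl group, so the methyl ends up trans and the bromoallyl arm cis to it, which sets quaternary C10 and predetermines the cis ring fusion.

Step 3
Reactants: 6
Product: 7 (5R,6S)-2,6-dimethyl-6-[2-(phenylsulfonyl)prop-2-en-1-yl]-5-(prop-1-en-2-yl)cyclohex-2-en-1-one
Conditions: PhSO2Na (1.5 equiv), CuI (10 mol %), L-proline sodium salt (20 mol %), DMSO, 95 °C
Reagents that add atoms: sodium benzenesulfinate, [Na+].[O-]S(=O)c1ccccc1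
Why: Ullmann-type copper-catalysed C–S cross-coupling of an alkenyl bromide with a sulfinate salt should give the 1,1-disubstituted vinyl sulfone with no stereocentre touched; copper is chosen because an alkenylpalladium species would insert into the nearby isopropenyl group, and the sulfone is introduced only now because the vinyl bromide, unlike a vinyl sulfone, is inert to the amide base of step 2.

Step 4
Reactants: 7
Product: 10 (4aR,8aS)-2,5,5,8a-tetramethyl-7-(phenylsulfonyl)-4a,5,6,7,8,8a-hexahydronaphthalen-1(4H)-one (C-7 epimer mixture), via tertiary radical 8 (not isolated), via sulfonyl-stabilised radical 9 (not isolated)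
Conditions: Fe(acac)3 (30 mol %), PhSiH3 (2.5 equiv), EtOH/HOCH2CH2OH (5:1), 60 °C
Reagents that add atoms: none
Why: A trivalent iron hydride, formed from Fe(acac)3 and PhSiH3, should transfer a hydrogen atom to the CH2 terminus of the electron-rich isopropenyl group, which turns that carbon into the second C4 methyl and leaves the tertiary C4 radical 8. This nucleophilic radical should add to the unsubstituted β-carbon C3 of the tethered vinyl sulfone, closing ring A in a 6-endo-trig mode, and the sulfonyl-stabilised radical 9 is then reduced by divalent iron and protonated by ethanol. The closest known reaction type is the MHAT-initiated reductive olefin coupling (radical Giese addition) of 1,1-disubstituted alkenes with vinyl sulfones and related acceptors, used here intramolecularly. No lasting stereocentre is created: C4 becomes the achiral gem-dimethyl carbon, the sulfone-bearing carbon forms as an epimer mixture that is erased in step 5, and the cis ring fusion follows from the cis relation of the C5 and C10 arms set in steps 1 and 2. The step needs chemoselective hydrogen-atom transfer to the isopropenyl group, secured by its being the only electron-rich alkene (enone and vinyl sulfone are electron-poor), and 6-endo rather than 5-exo closure, secured by the sulfonyl group on the internal alkene carbon, which makes C3 the electrophilic, unhindered terminus and would force a 5-exo attack to join two fully substituted carbons.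

Step 5
Reactants: 10
Product: 13 (2S,4aR,8aS)-2,5,5,8a-tetramethyloctahydronaphthalen-1(2H)-one, via lithium enolate 11 (not isolated), via C-2 epimer 12 (not isolated)
Conditions: Li (8 equiv), NH3(l)/THF, −78 °C; solid NH4Cl; then NaOMe (20 mol %), MeOH, 25 °C
Reagents that add atoms: none
Why: Birch-type dissolving-metal reduction should saturate the enone to its lithium enolate and cleave the alkyl–sulfonyl bond in the same pot, and methoxide equilibration of the protonated ketone should then settle C8 (C-2 of the decalone) as the epimer with an equatorial methyl cis to the angular methyl, because the other epimer places that methyl 1,3-diaxial to the axial C1 methylene of the cis-decalin.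

Step 6
Reactants: 13
Product: 14 (2S,4aR,8aS)-2,5,5,8a-tetramethyloctahydro-2H-spiro[naphthalene-1,2'-oxirane] (spiro centre not assigned)
Conditions: Me3SI, n-BuLi, THF, −10 → 25 °C
Reagents that add atoms: trimethylsulfonium iodide, C[S+](C)C.[I-]
Why: Corey–Chaykovsky epoxidation: the small sulfonium methylide is one of the few one-carbon nucleophiles that adds to a 2,2,6-trisubstituted cyclohexanone, it should attack the face away from the axial C1 methylene, and the new spiro centre is destroyed in step 7.

Step 7
Reactants: 14
Product: 15 (2S,4aR,8aS)-2,5,5,8a-tetramethyldecahydronaphthalene-1-carbaldehyde (C-1 epimer mixture)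
Conditions: BF3·OEt2 (20 mol %), CH2Cl2, −78 → −20 °C
Reagents that add atoms: none
Why: Meinwald rearrangement: Lewis-acid opening of the 1,1-disubstituted epoxide at its tertiary carbon followed by a 1,2-hydride shift from the CH2O carbon should give the homologated aldehyde (C11), whose α-centre C9 becomes sp2 in step 10 and therefore needs no control.

Step 8
Reactants: 16 2,4,5-trihydroxybenzaldehyde
Product: 17 2,4,5-tris(methoxymethoxy)benzaldehyde
Conditions: MOMCl (4 equiv), i-Pr2NEt (5 equiv), CH2Cl2, 0 → 40 °C
Reagents that add atoms: chloromethyl methyl ether, COCCl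
Why: Williamson-type acetal protection of all three phenols; the MOM ethers later direct ortho-lithiation and can be removed without strong protic acid.

Step 9
Reactants: 15; 17
Product: 21 3-{hydroxy[(2S,4aR,8aS)-2,5,5,8a-tetramethyldecahydronaphthalen-1-yl]methyl}-2,4,5-tris(methoxymethoxy)benzaldehyde (carbinol/C-1 epimer mixture), via lithium amino alkoxide 18 (not isolated), via aryllithium 19 (not isolated), via dilithium adduct 20 (not isolated)
Conditions: N-methylpiperazine/n-BuLi (1:1), THF, −20 °C, then 17; n-BuLi, −20 → 0 °C; 15, −78 → 0 °C; H2O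
Reagents that add atoms: none
Why: The aldehyde of 17 is masked in situ as its lithium α-amino alkoxide, directed ortho-metalation should then occur at the position flanked by two OMOM groups, and 1,2-addition of this aryllithium to aldehyde 15 forms the C11–aryl bond, with water releasing the formyl group; both carbinol epimers are used because C11 and C9 become sp2 in step 10.

Step 10
Reactants: 21
Product: 22 2,4,5-tris(methoxymethoxy)-3-[(E)-((2S,4aR,8aS)-2,5,5,8a-tetramethyloctahydronaphthalen-1(2H)-ylidene)methyl]benzaldehyde
Conditions: (±)-camphor-10-sulfonic acid (10 mol %), CH2Cl2, 4 Å molecular sieves, 0 → 25 °C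
Reagents that add atoms: none
Why: Acid-catalysed E1 dehydration: ionisation to the benzylic cation stabilised by the two ortho alkoxy groups leaves the C9 proton as the only β-hydrogen, all carbinol epimers converge on the same cation, and loss of that proton with the aryl group turned toward the C8 methine rather than toward quaternary C10 should give the E alkene.

Step 11
Reactants: 22
Product: 24 2,4,5-trihydroxy-3-[(E)-((2S,4aR,8aS)-2,5,5,8a-tetramethyloctahydronaphthalen-1(2H)-ylidene)methyl]benzaldehyde (target CNP0111013.2), via tris(trimethylsilyl) ether 23 (not isolated)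
Conditions: Me3SiOTf (6 equiv), 2,2'-bipyridyl (9 equiv), CH2Cl2, 0 → 25 °C; then H2O
Reagents that add atoms: none
Why: Buffered silyl-triflate cleavage of aryl MOM ethers to aryl silyl ethers, which hydrolyse when water is added; no strong protic acid is present, so the ortho-hydroxystyrene (prone to acid-induced cyclisation onto C9) and the aldehyde should survive.

**Compound list**

1 | (S)-(+)-carvone, (5S)-2-methyl-5-(prop-1-en-2-yl)cyclohex-2-en-1-one | CC1=CC[C@H](C(C)=C)CC1=O | starting material
2 | 2,3-dibromoprop-1-ene | BrCC(Br)=C | starting material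
3 | lithium enolate of 1 (cross-conjugated α′-enolate) | CC1=CC[C@H](C(C)=C)C=C1O[Li] | intermediate
4 | (5S,6R)-6-(2-bromoprop-2-en-1-yl)-2-methyl-5-(prop-1-en-2-yl)cyclohex-2-en-1-one | CC1=CC[C@H](C(C)=C)[C@@H](CC(Br)=C)C1=O | intermediate
5 | lithium enolate of 4 | CC1=CC[C@H](C(C)=C)C(CC(Br)=C)=C1O[Li] | intermediate
6 | (5R,6S)-6-(2-bromoprop-2-en-1-yl)-2,6-dimethyl-5-(prop-1-en-2-yl)cyclohex-2-en-1-one (6-methyl trans to isopropenyl) | CC1=CC[C@H](C(C)=C)[C@](C)(CC(Br)=C)C1=O | intermediate
7 | (5R,6S)-2,6-dimethyl-6-[2-(phenylsulfonyl)prop-2-en-1-yl]-5-(prop-1-en-2-yl)cyclohex-2-en-1-one | CC1=CC[C@H](C(C)=C)[C@](C)(CC(=C)S(=O)(=O)c2ccccc2)C1=O | intermediate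
8 | tertiary C4 radical from 7 (2-propyl radical on C5) | CC1=CC[C@H]([C](C)C)[C@](C)(CC(=C)S(=O)(=O)c2ccccc2)C1=O | intermediate
9 | cyclised α-sulfonyl radical (radical at C2 of ring A) | CC1=CC[C@@H]2C(C)(C)C[C](S(=O)(=O)c3ccccc3)C[C@]2(C)C1=O | intermediate
10 | (4aR,8aS)-2,5,5,8a-tetramethyl-7-(phenylsulfonyl)-4a,5,6,7,8,8a-hexahydronaphthalen-1(4H)-one, cis-fused, C-7 epimers | CC1=CC[C@@H]2C(C)(C)CC(S(=O)(=O)c3ccccc3)C[C@]2(C)C1=O | intermediate
11 | lithium enolate from reduction of 10 (C8=C9 enolate, sulfone removed) | CC=1CC[C@@H]2C(C)(C)CCC[C@]2(C)C=1O[Li] | intermediate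
12 | (2R,4aR,8aS)-2,5,5,8a-tetramethyloctahydronaphthalen-1(2H)-one (C-2 epimer of 13) | C[C@@H]1CC[C@@H]2C(C)(C)CCC[C@]2(C)C1=O | intermediate
13 | (2S,4aR,8aS)-2,5,5,8a-tetramethyloctahydronaphthalen-1(2H)-one, cis-fused | C[C@H]1CC[C@@H]2C(C)(C)CCC[C@]2(C)C1=O | intermediate
14 | (2S,4aR,8aS)-2,5,5,8a-tetramethyloctahydro-2H-spiro[naphthalene-1,2'-oxirane], spiro centre not assigned | C[C@H]1CC[C@@H]2C(C)(C)CCC[C@]2(C)C13CO3 | intermediate
15 | (2S,4aR,8aS)-2,5,5,8a-tetramethyldecahydronaphthalene-1-carbaldehyde, C-1 epimers | C[C@H]1CC[C@@H]2C(C)(C)CCC[C@]2(C)C1C=O | intermediate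
16 | 2,4,5-trihydroxybenzaldehyde | O=Cc1cc(O)c(O)cc1O | starting material
17 | 2,4,5-tris(methoxymethoxy)benzaldehyde | O=Cc1cc(OCOC)c(OCOC)cc1OCOC | intermediate
18 | lithium α-amino alkoxide of 17 (N-methylpiperazine adduct) | [Li]OC(N1CCN(C)CC1)c1cc(OCOC)c(OCOC)cc1OCOC | intermediate
19 | 3-lithio derivative of 18 (lithium between the 2- and 4-OMOM groups) | [Li]OC(N1CCN(C)CC1)c1cc(OCOC)c(OCOC)c([Li])c1OCOC | intermediate
20 | dilithium adduct of 19 and 15 (lithium carbinolate, amino alkoxide intact) | C[C@H]1CC[C@@H]2C(C)(C)CCC[C@]2(C)C1C(O[Li])c1c(OCOC)c(OCOC)cc(C(O[Li])N3CCN(C)CC3)c1OCOC | intermediate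
21 | 3-{hydroxy[(2S,4aR,8aS)-2,5,5,8a-tetramethyldecahydronaphthalen-1-yl]methyl}-2,4,5-tris(methoxymethoxy)benzaldehyde, carbinol and C-1 epimers | C[C@H]1CC[C@@H]2C(C)(C)CCC[C@]2(C)C1C(O)c1c(OCOC)c(OCOC)cc(C=O)c1OCOC | intermediate
22 | 2,4,5-tris(methoxymethoxy)-3-[(E)-((2S,4aR,8aS)-2,5,5,8a-tetramethyloctahydronaphthalen-1(2H)-ylidene)methyl]benzaldehyde | C[C@H]1CC[C@@H]2C(C)(C)CCC[C@]2(C)/C1=C/c1c(OCOC)c(OCOC)cc(C=O)c1OCOC | intermediate
23 | tris(trimethylsilyl) ether of the target | C[C@H]1CC[C@@H]2C(C)(C)CCC[C@]2(C)/C1=C/c1c(O[Si](C)(C)C)c(O[Si](C)(C)C)cc(C=O)c1O[Si](C)(C)C | intermediate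
24 | 2,4,5-trihydroxy-3-[(E)-((2S,4aR,8aS)-2,5,5,8a-tetramethyloctahydronaphthalen-1(2H)-ylidene)methyl]benzaldehyde (CNP0111013.2) | C[C@H]1CC[C@@H]2C(C)(C)CCC[C@]2(C)/C1=C/c1c(O)c(O)cc(C=O)c1O | target

**Step count and risks**

Total step count: 11 (steps 1–7 and 9–11 on the main line, step 8 for the arene fragment).
Longest linear sequence: 10 steps, from (S)-carvone 1 to 24.

Steps most likely to fail:

Step 4 (key step). The tertiary radical may be reduced before it cyclises (net hydrogenation of the isopropenyl group), or hydrogen-atom transfer may go to the enone or vinyl sulfone instead. The fallback sets out from 7 and comes back to the route at 10. Markovnikov addition of HBr (33% HBr in AcOH, CH2Cl2, 0 °C) to the isopropenyl group should give the tertiary bromide (5S,6S)-5-(2-bromopropan-2-yl)-2,6-dimethyl-6-[2-(phenylsulfonyl)prop-2-en-1-yl]cyclohex-2-en-1-one F1. Slow addition of n-Bu3SnH with AIBN in benzene at 80 °C then generates the same C4 radical by bromine-atom abstraction at low hydride concentration, and the same 6-endo closure should give 10.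

Step 3. Activation of the hindered 2-bromoalkene by monovalent copper may be too slow, or the substrate may degrade in hot DMSO. The fallback sets out from 1 and comes back to the route at 7. Lithium enolate 3 (LiN(i-Pr)2, THF, −78 °C) is alkylated by SN2′ addition–elimination with commercial 2,3-bis(phenylsulfonyl)prop-1-ene to give (5S,6R)-2-methyl-6-[2-(phenylsulfonyl)prop-2-en-1-yl]-5-(prop-1-en-2-yl)cyclohex-2-en-1-one F2. KN(SiMe3)2 is then added to F2 in the presence of MeI at −78 °C, so that the potassium enolate of F2 F3 is methylated as it forms, anti to the isopropenyl group, to give 7. The internal quench is meant to keep the enolate from adding to the vinyl sulfone.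

Step 9. The bulky, basic aryllithium may enolise the hindered α-branched aldehyde instead of adding to it. The fallback sets out from 15 and 17 and comes back to the route at 22, replacing carbonyl addition and dehydration by a cross-coupling. Aldehyde 15 is deprotonated with KN(SiMe3)2 (THF, −78 °C) to the potassium enolate of 15 F4, which is trapped with PhNTf2 as the enol triflate [(E)-((2S,4aR,8aS)-2,5,5,8a-tetramethyloctahydronaphthalen-1(2H)-ylidene)methyl] trifluoromethanesulfonate F5, with the triflate expected on the C8 side. Separately, 17 is protected and lithiated as in step 9 (18, then 19) and quenched with 2-isopropoxy-4,4,5,5-tetramethyl-1,3,2-dioxaborolane and water to give 2,4,5-tris(methoxymethoxy)-3-(4,4,5,5-tetramethyl-1,3,2-dioxaborolan-2-yl)benzaldehyde F6. Suzuki–Miyaura coupling of F5 and F6 (Pd(OAc)2, SPhos, K3PO4, THF/H2O, 40 °C) should give 22 with retention of alkene geometry.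

**Further compounds**

F1 | step 4 | (5S,6S)-5-(2-bromopropan-2-yl)-2,6-dimethyl-6-[2-(phenylsulfonyl)prop-2-en-1-yl]cyclohex-2-en-1-one | CC1=CC[C@H](C(C)(C)Br)[C@](C)(CC(=C)S(=O)(=O)c2ccccc2)C1=O
F2 | step 3 | (5S,6R)-2-methyl-6-[2-(phenylsulfonyl)prop-2-en-1-yl]-5-(prop-1-en-2-yl)cyclohex-2-en-1-one | CC1=CC[C@H](C(C)=C)[C@@H](CC(=C)S(=O)(=O)c2ccccc2)C1=O
F3 | step 3 | potassium enolate of F2 | CC1=CC[C@H](C(C)=C)C(CC(=C)S(=O)(=O)c2ccccc2)=C1O[K]
F4 | step 9 | potassium enolate of 15 | C[C@H]1CC[C@@H]2C(C)(C)CCC[C@]2(C)C1=CO[K]
F5 | step 9 | [(E)-((2S,4aR,8aS)-2,5,5,8a-tetramethyloctahydronaphthalen-1(2H)-ylidene)methyl] trifluoromethanesulfonate | C[C@H]1CC[C@@H]2C(C)(C)CCC[C@]2(C)/C1=C/OS(=O)(=O)C(F)(F)F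
F6 | step 9 | 2,4,5-tris(methoxymethoxy)-3-(4,4,5,5-tetramethyl-1,3,2-dioxaborolan-2-yl)benzaldehyde | O=Cc1cc(OCOC)c(OCOC)c(B2OC(C)(C)C(C)(C)O2)c1OCOC
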